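## Retrosynthetic overview
1. The target comes from one cold acid hydrolysis of an N-tert-butylsulfinyl, O-methoxymethyl (MOM) protected adduct. No ring is formed after the coupling.
2. Key cut: C3 (lactam)–C2 (dienone). Each carbon is the acidic, donor position of its own fragment. The dione carbon is used with inverted polarity as a 2-iodo vinylogous ester (α-keto-vinyl cation, an enolonium equivalent). The lactam carbon is used as its chiral zinc enolate (an α-amino carbanion, the reverse of the N-acyliminium ion). Palladium joins them and the sulfinyl group sets C3.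
3. The iodo dienone comes from orcinol by C2 iodination, mono-MOM ether formation, and a double ortho C-prenylation that dearomatises the bought arene.
4. The sulfinyl lactam comes from methyl 3-methoxy-2-methylbenzoate by benzylic bromination, then N-alkylation and lactamisation with tert-butanesulfinamide.
5. Ring order: both six-membered rings are bought as arenes. The lactam ring is closed in step 2 and the orcinol ring is dearomatised in step 5.

Assumption: C3 of the target is read as (S) (priorities N > dienone C > aryl C > H), and the sulfinyl group is taken to direct bond formation at C3 anti to its tert-butyl group in the metal-chelated enolate, as in its simple alkylations.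

## Route

Step 1
Reactants: 1 methyl 3-methoxy-2-methylbenzoate
Product: 2 methyl 2-(bromomethyl)-3-methoxybenzoate
Conditions: NBS (1.05 equiv), AIBN (5 mol %), PhCF3, 85 °C
Reagents that add atoms: N-bromosuccinimide, O=C1CCC(=O)N1Br
Why: Wohl–Ziegler bromination; the 2-methyl group holds the only benzylic C–H bonds, and radical conditions in a non-polar solvent suppress ionic ring bromination of the anisole.

Step 2
Reactants: 2 methyl 2-(bromomethyl)-3-methoxybenzoate; 3 2-methylpropane-2-sulfinamide, used as whichever enantiomer delivers the 3S adduct in step 6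
Product: 5 2-(tert-butylsulfinyl)-4-methoxyisoindolin-1-one, via N-benzyl sulfinamide 4 (not isolated)
Conditions: 3, NaH (2.2 equiv), THF/DMF 5:1, 0 °C; then 2, 0 °C → rt
Reagents that add atoms: none
Why: SN2 N-alkylation of the sulfinamide anion, then 5-exo-trig lactamisation of the second anion onto the ortho ester; ring closure outruns a second alkylation and the sulfur stereocentre is not touched.

Step 3
Reactants: 6 orcinol (5-methylbenzene-1,3-diol)
Product: 7 2-iodo-5-methylbenzene-1,3-diol
Conditions: I2 (1.05 equiv), NaHCO3 (1.1 equiv), H2O, 0 °C → rt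
Reagents that add atoms: iodine, II
Why: Electrophilic aromatic iodination; in aqueous bicarbonate resorcinols are iodinated kinetically between the two hydroxyl groups, and the 5-methyl group further shields C4 and C6.

Step 4
Reactants: 7 2-iodo-5-methylbenzene-1,3-diol
Product: 8 2-iodo-3-(methoxymethoxy)-5-methylphenol
Conditions: MOMCl (1.0 equiv), i-Pr2NEt (1.1 equiv), CH2Cl2, 0 °C
Reagents that add atoms: chloromethyl methyl ether (MOMCl), COCCl
Why: Williamson-type mono-O-alkylation of a symmetric diol; the outcome is statistical, the mono-ether is separated by chromatography, and the diol and bis-ether are recycled.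

Step 5
Reactants: 8 2-iodo-3-(methoxymethoxy)-5-methylphenol; 9 prenyl bromide (1-bromo-3-methylbut-2-ene)
Product: 11 2-iodo-3-(methoxymethoxy)-5-methyl-6,6-bis(3-methylbut-2-en-1-yl)cyclohexa-2,4-dien-1-one, via ortho-prenyl phenol 10 (not isolated)
Conditions: NaH (2.3 equiv), 9 (2.3 equiv), toluene, 0 → 40 °C
Reagents that add atoms: none
Why: Ortho-selective C-alkylation of a tight sodium phenoxide ion pair in a non-polar solvent (alkylative dearomatisation); iodine blocks C2 and only one oxygen is anionic, so both prenyl groups go to C6, the first with rearomatisation and the second giving the 6,6-disubstituted dienone, and no stereocentre arises because the two groups are identical.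

Step 6
Reactants: 5 2-(tert-butylsulfinyl)-4-methoxyisoindolin-1-one; 11 2-iodo-3-(methoxymethoxy)-5-methyl-6,6-bis(3-methylbut-2-en-1-yl)cyclohexa-2,4-dien-1-one
Product: 14 (3S)-2-(tert-butylsulfinyl)-4-methoxy-3-[2-(methoxymethoxy)-4-methyl-5,5-bis(3-methylbut-2-en-1-yl)-6-oxocyclohexa-1,3-dien-1-yl]isoindolin-1-one, via lithium enolate 12 (not isolated), via chlorozinc enolate 13 (not isolated)
Conditions: 5 (1.3 equiv), LiN(i-Pr)2 (1.3 equiv), THF, −78 °C; ZnCl2 (1.4 equiv), −78 °C → rt; then 11, Pd(dba)2 (5 mol %), P(t-Bu)3 (6 mol %), THF, rt → 45 °C; chromatography removes any minor C3 epimer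
Reagents that add atoms: none
Why: Proposed new method: oxidative addition of zerovalent palladium into the C–I bond of 11 turns the normally nucleophilic C2 of the masked 1,3-dione into an electrophilic α-keto-vinyl palladium iodide, the weakly basic zinc enolate 13 (metal chelated by enolate O and sulfinyl O, tert-butyl covering one face) transmetalates through C3 on the open face, and reductive elimination with retention gives 3S, the sulfinyl enantiomer being chosen for the required face; there is no β-hydrogen, Heck closure onto a prenyl group would need a bridgehead alkene, and zinc enolates are too weakly basic to epimerise 14 or to add to the dienone at a competitive rate; the closest known reaction types are Pd-catalysed α-arylation and alkenylation of zinc amide enolates (including auxiliary-controlled cases), Pd-catalysed C3 arylation of isoindolinones, the highly diastereoselective alkylation of lithiated N-tert-butylsulfinyl isoindolinones, and Negishi coupling of 2-iodo enones.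

Step 7
Reactants: 14 (3S)-2-(tert-butylsulfinyl)-4-methoxy-3-[2-(methoxymethoxy)-4-methyl-5,5-bis(3-methylbut-2-en-1-yl)-6-oxocyclohexa-1,3-dien-1-yl]isoindolin-1-one
Product: 15 (3S)-3-[2-hydroxy-4-methyl-5,5-bis(3-methylbut-2-en-1-yl)-6-oxocyclohexa-1,3-dien-1-yl]-4-methoxyisoindolin-1-one (target)
Conditions: 2 M aq HCl/THF 1:4, 0 °C → rt, 1–2 h; pH 5 buffer work-up
Reagents that add atoms: none
Why: Acid hydrolysis; the N-acyl sulfinamide S–N bond and the vinylogous MOM ester (an acyl acetal) are far more acid-labile than the aryl methyl ether or the prenyl alkenes, no bond at C3 is broken, and the short cold exposure avoids retro-Mannich racemisation and closure of the enol onto a prenyl group.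

## Compound list
1 | methyl 3-methoxy-2-methylbenzoate | COC(=O)c1cccc(OC)c1C | starting material
2 | methyl 2-(bromomethyl)-3-methoxybenzoate | COC(=O)c1cccc(OC)c1CBr | intermediate
3 | 2-methylpropane-2-sulfinamide (one enantiomer; the SMILES omit the sulfur configuration here and in its derivatives) | CC(C)(C)S(=O)N | starting material
4 | methyl 2-{[(tert-butylsulfinyl)amino]methyl}-3-methoxybenzoate (not isolated) | CC(C)(C)S(=O)NCc1c(OC)cccc1C(=O)OC | intermediate
5 | 2-(tert-butylsulfinyl)-4-methoxyisoindolin-1-one | CC(C)(C)S(=O)N1Cc2c(OC)cccc2C1=O | intermediate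
6 | orcinol (5-methylbenzene-1,3-diol) | Cc1cc(O)cc(O)c1 | starting material
7 | 2-iodo-5-methylbenzene-1,3-diol | Cc1cc(O)c(I)c(O)c1 | intermediate
8 | 2-iodo-3-(methoxymethoxy)-5-methylphenol | COCOc1cc(C)cc(O)c1I | intermediate
9 | prenyl bromide (1-bromo-3-methylbut-2-ene) | CC(C)=CCBr | starting material
10 | 2-iodo-3-(methoxymethoxy)-5-methyl-6-(3-methylbut-2-en-1-yl)phenol (not isolated) | COCOc1cc(C)c(CC=C(C)C)c(O)c1I | intermediate
11 | 2-iodo-3-(methoxymethoxy)-5-methyl-6,6-bis(3-methylbut-2-en-1-yl)cyclohexa-2,4-dien-1-one | COCOC1=C(I)C(=O)C(CC=C(C)C)(CC=C(C)C)C(C)=C1 | intermediate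
12 | lithium 2-(tert-butylsulfinyl)-4-methoxy-2H-isoindol-1-olate (not isolated) | CC(C)(C)S(=O)n1cc2c(OC)cccc2c1O[Li] | intermediate
13 | chlorozinc 2-(tert-butylsulfinyl)-4-methoxy-2H-isoindol-1-olate (not isolated) | CC(C)(C)S(=O)n1cc2c(OC)cccc2c1O[Zn]Cl | intermediate
14 | (3S)-2-(tert-butylsulfinyl)-4-methoxy-3-[2-(methoxymethoxy)-4-methyl-5,5-bis(3-methylbut-2-en-1-yl)-6-oxocyclohexa-1,3-dien-1-yl]isoindolin-1-one | CC(C)(C)S(=O)N1[C@H](C2=C(OCOC)C=C(C)C(CC=C(C)C)(CC=C(C)C)C2=O)c2c(OC)cccc2C1=O | intermediate
15 | (3S)-3-[2-hydroxy-4-methyl-5,5-bis(3-methylbut-2-en-1-yl)-6-oxocyclohexa-1,3-dien-1-yl]-4-methoxyisoindolin-1-one | COc1cccc2c1[C@@H](C1=C(O)C=C(C)C(CC=C(C)C)(CC=C(C)C)C1=O)NC2=O | target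

## Step count and risks
Total step count: 7.
Longest linear sequence: 5 (steps 3, 4, 5, 6 and 7, from orcinol).

**Most likely to fail: step 6.**
- Risk: the vinyl iodide is tetrasubstituted and flanked on both sides. The sulfinyl group may slow the catalyst. The diastereoselectivity of a palladium-mediated bond formation under sulfinyl control is untested.
- Fallback, setting out from 8 (with zinc enolate 13 made from 5 as before) and coming back at 14: the coupling is done on the flat, base-stable arene and the dearomatisation is moved behind it.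
- Phenol 8 is silylated (TBSCl, imidazole, DMF) to tert-butyl[2-iodo-3-(methoxymethoxy)-5-methylphenoxy]dimethylsilane F1.
- F1 is coupled with 13 (enantiomer giving 3S) under zerovalent palladium catalysis at 60–70 °C. This is an enolate arylation with close precedent for isoindolinones. It gives (3S)-2-(tert-butylsulfinyl)-3-[2-(tert-butyldimethylsilyloxy)-6-(methoxymethoxy)-4-methylphenyl]-4-methoxyisoindolin-1-one F2.
- Bu4NF frees (3S)-2-(tert-butylsulfinyl)-3-[2-hydroxy-6-(methoxymethoxy)-4-methylphenyl]-4-methoxyisoindolin-1-one F3.
- The lactam substituent now blocks the position between the two oxygens and the sulfinyl group protects nitrogen. The double ortho prenylation (NaH, 9, toluene, base kept stoichiometric) then runs through (3S)-2-(tert-butylsulfinyl)-3-[2-hydroxy-6-(methoxymethoxy)-4-methyl-3-(3-methylbut-2-en-1-yl)phenyl]-4-methoxyisoindolin-1-one F4 to 14.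

**Second: step 5.**
- Risk: O-prenylation, para attack at C4 and ipso attack at the iodine-bearing carbon all compete with the second, dearomatising alkylation.
- Fallback, setting out from 7 and coming back at 11 (it bypasses step 4): the unprotected diol is C-prenylated twice as its dianion in a protic medium (KOH, H2O/MeOH, 9, 0 °C), where solvation of oxygen favours carbon attack.
- This runs through 2-iodo-5-methyl-4-(3-methylbut-2-en-1-yl)benzene-1,3-diol F5 to the vinylogous acid 3-hydroxy-2-iodo-5-methyl-6,6-bis(3-methylbut-2-en-1-yl)cyclohexa-2,4-dien-1-one F6.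
- F6 alone among the products dissolves in aqueous NaHCO3, so it is separated from the aromatic 4,6-diprenyl and O-prenyl by-products by extraction.
- MOMCl with i-Pr2NEt then alkylates the less hindered oxygen, remote from the quaternary carbon, to give 11.

**Third: step 2.**
- Risk: the methoxide released on ring closure may strip the activated sulfinyl group from 5. Over-alkylation of the sulfinamide is also possible.
- Fallback, setting out from 2 and coming back at 5: the C–N bond is made by reductive amination instead of alkylation.
- Bromide 2 is oxidised with N-methylmorpholine N-oxide (MeCN, rt) to methyl 2-formyl-3-methoxybenzoate F7.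
- F7 is condensed with 3 (Ti(OEt)4, THF) to methyl 2-[(E)-(tert-butylsulfinylimino)methyl]-3-methoxybenzoate F8.
- NaBH4 (−40 → 0 °C) reduces the C=N bond to 4, which lactamises in the same flask to 5.

## Further compounds
F1 | step 6 | tert-butyl[2-iodo-3-(methoxymethoxy)-5-methylphenoxy]dimethylsilane | COCOc1cc(C)cc(O[Si](C)(C)C(C)(C)C)c1I
F2 | step 6 | (3S)-2-(tert-butylsulfinyl)-3-[2-(tert-butyldimethylsilyloxy)-6-(methoxymethoxy)-4-methylphenyl]-4-methoxyisoindolin-1-one | CC(C)(C)S(=O)N1[C@H](c2c(OCOC)cc(C)cc2O[Si](C)(C)C(C)(C)C)c2c(OC)cccc2C1=O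
F3 | step 6 | (3S)-2-(tert-butylsulfinyl)-3-[2-hydroxy-6-(methoxymethoxy)-4-methylphenyl]-4-methoxyisoindolin-1-one | CC(C)(C)S(=O)N1[C@H](c2c(OCOC)cc(C)cc2O)c2c(OC)cccc2C1=O
F4 | step 6 | (3S)-2-(tert-butylsulfinyl)-3-[2-hydroxy-6-(methoxymethoxy)-4-methyl-3-(3-methylbut-2-en-1-yl)phenyl]-4-methoxyisoindolin-1-one | CC(C)(C)S(=O)N1[C@H](c2c(OCOC)cc(C)c(CC=C(C)C)c2O)c2c(OC)cccc2C1=O
F5 | step 5 | 2-iodo-5-methyl-4-(3-methylbut-2-en-1-yl)benzene-1,3-diol | Cc1cc(O)c(I)c(O)c1CC=C(C)C
F6 | step 5 | 3-hydroxy-2-iodo-5-methyl-6,6-bis(3-methylbut-2-en-1-yl)cyclohexa-2,4-dien-1-one | OC1=C(I)C(=O)C(CC=C(C)C)(CC=C(C)C)C(C)=C1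
F7 | step 2 | methyl 2-formyl-3-methoxybenzoate | COC(=O)c1cccc(OC)c1C=O
F8 | step 2 | methyl 2-[(E)-(tert-butylsulfinylimino)methyl]-3-methoxybenzoate | CC(C)(C)S(=O)/N=C/c1c(OC)cccc1C(=O)OC
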